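**Strategy.** Everything rests on cutting two bonds at the γ-lactone: C7–C8 and C11–C13 (germacrane numbering). In the lactone ring O6–C6–C7–C11–C12, C7 is β and C11 is α to the C12 carbonyl, so a C6-substituted butenolide accepts a C8 acyl-anion equivalent at C7 and an aminomethyl cation at C11. One operation therefore joins three components, sets C7 trans to C6 and installs the masked C13 methylene. The precursors are a silylated (S)-hydroxymethylbutenolide, a 2-substituted 1,3-dithiane carrying C9, C10, C14 and C1–C3 with the ring-cis C1=C10 alkene in place, and dimethylmethyleneiminium iodide. The ten-membered ring is closed later at C4=C5.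

Key step: step 9

Remarks on the chemistry (one line each):
- Numbering: germacrane locants are used throughout (ring carbons C1–C10; lactone O6–C6–C7–C11–C12; C13 on C11; C14 on C10; C15 on C4). TES = triethylsilyl, TBS = tert-butyldimethylsilyl, TBDPS = tert-butyldiphenylsilyl.
- Protecting groups: the C14 oxygen is carried as a TBDPS ether, because an allylic benzyl-type ether is open to Wittig rearrangement during the butyllithium metalation and its oxidative removal would collide with the tertiary amine; the C3, C5 and C14 oxygens bear TES, TBS and TBDPS so that each is released in turn.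
- Geometry: the C1=C10 alkene keeps one shape from its formation onward (C9 cis to C2); its CIP label changes from Z (bromides) to E once carbon replaces bromine on C9. Both ring alkenes of the target are cis within the ring although E by CIP.
- Descriptors: the target is (6R,7R,8S); C6 is labelled S in the acyclic intermediates only because the CIP rank of C5 differs, and the centre is never inverted.
- Assumption: the Morita–Baylis–Hillman adduct is racemic and C4 of the acyclic phosphonates is an epimer mixture; both centres are erased later.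

Step 1
Reactants: 1 (S)-5-(hydroxymethyl)furan-2(5H)-one
Product: 2 (S)-5-[(tert-butyldimethylsilyloxy)methyl]furan-2(5H)-one
Conditions: TBSCl, imidazole, CH2Cl2, 0 °C → rt
Reagents that add atoms: tert-butyldimethylsilyl chloride, CC(C)(C)[Si](C)(C)Cl
Why: Imidazole-promoted O-silylation of the primary alcohol is fast and mild enough to leave the acidic γ-proton and the C6 stereocentre untouched.

Step 2
Reactants: 3 propane-1,3-diol
Product: 4 3-(triethylsilyloxy)propan-1-ol
Conditions: TESCl (1 equiv), imidazole, 3 (4 equiv), THF, 0 °C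
Reagents that add atoms: triethylsilyl chloride, CC[Si](Cl)(CC)CC
Why: Statistical O-silylation with the diol in excess should give the mono-TES ether.

Step 3
Reactants: 4 3-(triethylsilyloxy)propan-1-ol
Product: 5 3-(triethylsilyloxy)propanal
Conditions: TEMPO (cat.), PhI(OAc)2, CH2Cl2, rt
Reagents that add atoms: none
Why: Oxoammonium (TEMPO) oxidation stops at the aldehyde under non-basic conditions, so the β-silyloxy aldehyde should not eliminate.

Step 4
Reactants: 5 3-(triethylsilyloxy)propanal; 6 methyl acrylate
Product: 7 methyl 3-hydroxy-2-methylidene-5-(triethylsilyloxy)pentanoate (racemic)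
Conditions: DABCO (0.5 equiv), neat 6 (4 equiv), rt, 5 d
Reagents that add atoms: none
Why: Morita–Baylis–Hillman reaction, in which the DABCO–acrylate ammonium enolate adds to the unhindered aldehyde; the racemic carbinol centre is erased in step 5.

Step 5
Reactants: 7 methyl 3-hydroxy-2-methylidene-5-(triethylsilyloxy)pentanoate
Product: 8 methyl (2Z)-2-(bromomethyl)-5-(triethylsilyloxy)pent-2-enoate
Conditions: NBS, Me2S, CH2Cl2, 0 °C → rt
Reagents that add atoms: N-bromosuccinimide, O=C1CCC(=O)N1Br
Why: Corey–Kim-type activation of the allylic alcohol followed by SN2′ attack of bromide gives the conjugated, thermodynamically preferred enoate in which CH2Br (the future C9) is cis to the C2 chain.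

Step 6
Reactants: 8 methyl (2Z)-2-(bromomethyl)-5-(triethylsilyloxy)pent-2-enoate
Product: 9 (2Z)-2-(bromomethyl)-5-(triethylsilyloxy)pent-2-en-1-ol
Conditions: i-Bu2AlH (2.3 equiv), CH2Cl2, −78 °C; aq. KNaC4H4O6 work-up
Reagents that add atoms: none
Why: 1,2-Hydride reduction of the conjugated ester by i-Bu2AlH at −78 °C is faster than attack on the allylic bromide and keeps the alkene geometry.

Step 7
Reactants: 9 (2Z)-2-(bromomethyl)-5-(triethylsilyloxy)pent-2-en-1-ol
Product: 10 tert-butyl{[(2Z)-2-(bromomethyl)-5-(triethylsilyloxy)pent-2-en-1-yl]oxy}diphenylsilane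
Conditions: TBDPSCl, imidazole, CH2Cl2, 0 °C
Reagents that add atoms: tert-butyldiphenylsilyl chloride, CC(C)(C)[Si](Cl)(c1ccccc1)c1ccccc1
Why: O-Silylation of the primary allylic alcohol should outpace N-alkylation of imidazole by the allylic bromide at 0 °C.

Step 8
Reactants: 11 1,3-dithiane; 10 tert-butyl{[(2Z)-2-(bromomethyl)-5-(triethylsilyloxy)pent-2-en-1-yl]oxy}diphenylsilane
Product: 13 2-[(2E)-2-(tert-butyldiphenylsilyloxymethyl)-5-(triethylsilyloxy)pent-2-en-1-yl]-1,3-dithiane, via 2-lithio-1,3-dithiane 12 (not isolated)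
Conditions: 11, n-BuLi, THF, −30 °C; then 10, −78 → −30 °C
Reagents that add atoms: none
Why: Corey–Seebach alkylation, in which the lithiated dithiane displaces the primary allylic bromide by direct SN2 (the substituted γ-carbon disfavours SN2′), so C9 stays cis to C2.

Step 9
Reactants: 13 2-[(2E)-2-(tert-butyldiphenylsilyloxymethyl)-5-(triethylsilyloxy)pent-2-en-1-yl]-1,3-dithiane; 2 (S)-5-[(tert-butyldimethylsilyloxy)methyl]furan-2(5H)-one; 14 dimethylmethyleneiminium iodide
Product: 17 (3R,4S,5S)-three-component lactone (C8 dithiane on C7; dimethylaminomethyl on C11; TBS-oxymethyl on C6; all-trans), via lithiated dithiane 15 (not isolated), via lithium lactone enolate 16 (not isolated)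
Conditions: 13, n-BuLi, THF, −30 °C, 2 h; HMPA, −78 °C; 2, −78 °C; then 14, −78 → 0 °C
Reagents that add atoms: none
Why: n-BuLi removes the dithiane C–H of 13 to give the C8 acyl-anion equivalent 15, which adds to C7 of butenolide 2 (Michael addition) to give enolate 16, and 16 is alkylated at C11 by the iminium carbon of 14 (Mannich reaction). The closest known reaction type is the tandem conjugate addition of lithiated dithianes to 5-substituted butenolides with capture of the lactone enolate by a carbon electrophile. No ring is formed. C7 is set by the C6 silyloxymethyl group, which shields one face of the flat butenolide so that the carbanion enters anti to it; C11 is set by the bulky C7 dithianyl group, the iminium ion approaching trans to it, and this centre is erased in step 27. The step needs 1,4- rather than 1,2-addition and no proton removal at C6; HMPA-solvated ion pairs at −78 °C and the bulk of the 2,2-disubstituted dithianyl anion should secure both. C6 and the C1=C10 geometry are not touched.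

Step 10
Reactants: 17 three-component lactone
Product: 18 C8 ketone (dithiane removed; otherwise as 17)
Conditions: Hg(ClO4)2·3H2O, CaCO3, THF/H2O (5:1), 0 °C, 15 min; crude product used at once
Reagents that add atoms: water, O
Why: Dithioacetal hydrolysis, in which thiophilic divalent mercury binds both sulfur atoms and water captures the thionium ion, while CaCO3 keeps the medium neutral so the silyl ethers and the β,γ-unsaturated ketone survive the short contact.

Step 11
Reactants: 18 C8 ketone
Product: 19 (8S)-alcohol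
Conditions: (R)-2-methyl-CBS-oxazaborolidine (0.5 equiv), catecholborane (3 equiv), toluene/CH2Cl2, −78 °C; MeOH, then aq. NaHCO3
Reagents that add atoms: none
Why: Corey–Bakshi–Shibata reduction, in which the (R)-oxazaborolidine treats branched C7 as the large and C9H2 as the small group and delivers hydride to the face that gives the (8S)-carbinol by reagent control.

Step 12
Reactants: 19 (8S)-alcohol
Product: 20 O8-TBS ether
Conditions: TBSOTf, 2,6-lutidine, CH2Cl2, −78 → 0 °C
Reagents that add atoms: tert-butyldimethylsilyl triflate, CC(C)(C)[Si](C)(C)OS(=O)(=O)C(F)(F)F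
Why: Silyl triflate silylation of the hindered secondary alcohol, which blocks translactonisation to O8 and later oxidation at C8.

Step 13
Reactants: 20 O8-TBS ether
Product: 21 C3 primary alcohol
Conditions: PPTS (2 equiv), MeOH/CH2Cl2 (1:1), 0 °C; aq. NaHCO3 work-up
Reagents that add atoms: none
Why: Selective acid-catalysed methanolysis, the primary TES ether being far more labile than the primary TBS, secondary TBS and TBDPS ethers (the amine consumes the first equivalent of acid).

Step 14
Reactants: 21 C3 primary alcohol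
Product: 22 C3 primary iodide
Conditions: I2, PPh3, imidazole, CH2Cl2, 0 °C
Reagents that add atoms: iodine, II
Why: Appel-type iodination (Garegg–Samuelsson conditions), in which iodide displaces the alkoxyphosphonium ion at the unhindered primary carbon.

Step 15
Reactants: 23 diethylphosphonoacetic acid; 24 ethanethiol
Product: 25 S-ethyl 2-(diethoxyphosphoryl)ethanethioate
Conditions: DCC, DMAP (cat.), CH2Cl2, 0 °C → rt
Reagents that add atoms: none
Why: Steglich-type carbodiimide coupling of a carboxylic acid with a thiol gives the thioester.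

Step 16
Reactants: 22 C3 primary iodide; 25 S-ethyl 2-(diethoxyphosphoryl)ethanethioate
Product: 27 C4 phosphonate thioester (C3–C4 bond; C4 epimer mixture), via sodium phosphonate carbanion 26 (not isolated)
Conditions: 25 (3 equiv), NaH (2.8 equiv), DMF/THF, 0 °C; then 22, 50 °C
Reagents that add atoms: none
Why: SN2 C-alkylation of the doubly stabilised, weakly basic phosphonate carbanion by the primary iodide, the excess of anion favouring substitution over E2 and monoalkylation.

Step 17
Reactants: 27 C4 phosphonate thioester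
Product: 28 C5 primary alcohol
Conditions: HF·pyridine, pyridine, THF, 0 °C → rt
Reagents that add atoms: none
Why: Selective desilylation, buffered HF·pyridine cleaving the primary TBS ether faster than the hindered secondary TBS and the TBDPS ethers.

Step 18
Reactants: 28 C5 primary alcohol
Product: 29 C5 aldehyde
Conditions: Dess–Martin periodinane, NaHCO3, CH2Cl2, 0 °C → rt; used without delay
Reagents that add atoms: none
Why: Dess–Martin oxidation under buffered, non-basic conditions should give the α-acyloxy aldehyde without epimerising C6.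

Step 19
Reactants: 29 C5 aldehyde
Product: 30 ten-membered thioester (C4=C5 formed; thioester trans to C6)
Conditions: LiCl (10 equiv), DBU (3 equiv), MeCN, rt, slow addition to 1 mM
Reagents that add atoms: none
Why: Intramolecular Horner–Wadsworth–Emmons olefination under Masamune–Roush conditions, in which the usual preference for the acyl group trans to the aldehyde residue coincides with the ring-cis geometry and gives, with the cis C1=C10 bond, a low-strain cis,cis-cyclodeca-1,5-diene.

Step 20
Reactants: 30 ten-membered thioester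
Product: 31 C15 enal
Conditions: Et3SiH, Pd/C (10%), acetone, rt
Reagents that add atoms: none
Why: Fukuyama reduction, in which zerovalent palladium inserts into the C–S bond and Et3SiH transfers hydride, gives the aldehyde without touching the lactone, silyl ethers or trisubstituted alkenes.

Step 21
Reactants: 31 C15 enal
Product: 32 C8,C14-diol
Conditions: HF·pyridine, THF, 0 °C → rt (prolonged)
Reagents that add atoms: none
Why: Fluoride-driven cleavage of both remaining silyl ethers (Si–F bond formation), to which lactone, enal and the protonated amine are inert.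

Step 22
Reactants: 32 C8,C14-diol
Product: 33 C14 acetate with free C8 hydroxyl
Conditions: AcCl (1.1 equiv), 2,4,6-collidine, CH2Cl2, −78 °C
Reagents that add atoms: acetyl chloride, CC(=O)Cl
Why: Kinetically selective acetylation, the unhindered primary allylic C14 hydroxyl reacting much faster than the secondary C8 hydroxyl flanked by C7.

Step 23
Reactants: 34 ethyl 2-(hydroxymethyl)acrylate
Product: 35 ethyl 2-[(tert-butyldimethylsilyloxy)methyl]acrylate
Conditions: TBSCl, imidazole, CH2Cl2, 0 °C → rt
Reagents that add atoms: tert-butyldimethylsilyl chloride, CC(C)(C)[Si](C)(C)Cl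
Why: Imidazole-promoted O-silylation of the primary allylic alcohol.

Step 24
Reactants: 35 ethyl 2-[(tert-butyldimethylsilyloxy)methyl]acrylate
Product: 36 2-[(tert-butyldimethylsilyloxy)methyl]acrylic acid
Conditions: LiOH, THF/H2O, 0 °C → rt; then aq. HCl to pH 4
Reagents that add atoms: lithium hydroxide, [Li+].[OH-]
Why: Saponification of the ethyl ester, the TBS ether being stable to aqueous base and to brief mild acidification.

Step 25
Reactants: 33 C14 acetate with free C8 hydroxyl; 36 2-[(tert-butyldimethylsilyloxy)methyl]acrylic acid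
Product: 37 O8 ester carrying the silylated side chain
Conditions: DCC, DMAP, CH2Cl2, 0 °C → rt
Reagents that add atoms: none
Why: Steglich esterification acylates the C8 hydroxyl at oxygen, so the (8S) configuration is retained.

Step 26
Reactants: 37 O8 ester carrying the silylated side chain
Product: 38 amine precursor of the target (free side-chain hydroxyl)
Conditions: HF·pyridine, pyridine, THF, 0 °C → rt
Reagents that add atoms: none
Why: Fluoride cleavage of the primary TBS ether, under which the acetate, both esters and the enal are stable.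

Step 27
Reactants: 38 amine precursor of the target
Product: 40 CNP0198933.2, via trimethylammonium iodide 39 (not isolated)
Conditions: MeI, MeCN, rt; then aq. NaHCO3, EtOAc, rt
Reagents that add atoms: none
Why: Exhaustive N-methylation followed by E1cB loss of trimethylamine from the β-ammonio lactone (elimination of a quaternised Mannich base) unmasks the C11=C13 methylene under conditions too mild to harm the other Michael acceptors.

**Compound list**

1 | (S)-5-(hydroxymethyl)furan-2(5H)-one | O=C1C=C[C@@H](CO)O1 | starting material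
2 | (S)-5-[(tert-butyldimethylsilyloxy)methyl]furan-2(5H)-one | O=C1C=C[C@@H](CO[Si](C)(C)C(C)(C)C)O1 | intermediate
3 | propane-1,3-diol | OCCCO | starting material
4 | 3-(triethylsilyloxy)propan-1-ol | OCCCO[Si](CC)(CC)CC | intermediate
5 | 3-(triethylsilyloxy)propanal | O=CCCO[Si](CC)(CC)CC | intermediate
6 | methyl acrylate | C=CC(=O)OC | starting material
7 | methyl 3-hydroxy-2-methylidene-5-(triethylsilyloxy)pentanoate (racemic) | C=C(C(=O)OC)C(O)CCO[Si](CC)(CC)CC | intermediate
8 | methyl (2Z)-2-(bromomethyl)-5-(triethylsilyloxy)pent-2-enoate | BrC/C(C(=O)OC)=C\CCO[Si](CC)(CC)CC | intermediate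
9 | (2Z)-2-(bromomethyl)-5-(triethylsilyloxy)pent-2-en-1-ol | BrC/C(CO)=C\CCO[Si](CC)(CC)CC | intermediate
10 | tert-butyl{[(2Z)-2-(bromomethyl)-5-(triethylsilyloxy)pent-2-en-1-yl]oxy}diphenylsilane | BrC/C(CO[Si](c1ccccc1)(c2ccccc2)C(C)(C)C)=C\CCO[Si](CC)(CC)CC | intermediate
11 | 1,3-dithiane | C1CSCSC1 | starting material
12 | 2-lithio-1,3-dithiane | [Li]C1SCCCS1 | intermediate (not isolated)
13 | 2-[(2E)-2-(tert-butyldiphenylsilyloxymethyl)-5-(triethylsilyloxy)pent-2-en-1-yl]-1,3-dithiane (C8 dithiane; C9 cis to C2) | C1CSC(SC1)C/C(CO[Si](c2ccccc2)(c3ccccc3)C(C)(C)C)=C\CCO[Si](CC)(CC)CC | intermediate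
14 | dimethylmethyleneiminium iodide | C=[N+](C)C.[I-] | starting material
15 | 2-lithio derivative of 13 | [Li]C1(SCCCS1)C/C(CO[Si](c2ccccc2)(c3ccccc3)C(C)(C)C)=C\CCO[Si](CC)(CC)CC | intermediate (not isolated)
16 | lithium enolate of the conjugate adduct (C7 dithianyl trans to C6 side chain) | [Li]OC1=C[C@H](C2(SCCCS2)C/C(CO[Si](c3ccccc3)(c4ccccc4)C(C)(C)C)=C\CCO[Si](CC)(CC)CC)[C@@H](CO[Si](C)(C)C(C)(C)C)O1 | intermediate (not isolated)
17 | (3R,4S,5S)-5-[(tert-butyldimethylsilyloxy)methyl]-3-[(dimethylamino)methyl]-4-{2-[(2E)-2-(tert-butyldiphenylsilyloxymethyl)-5-(triethylsilyloxy)pent-2-en-1-yl]-1,3-dithian-2-yl}oxolan-2-one | CN(C)C[C@@H]1C(=O)O[C@H](CO[Si](C)(C)C(C)(C)C)[C@H]1C2(SCCCS2)C/C(CO[Si](c3ccccc3)(c4ccccc4)C(C)(C)C)=C\CCO[Si](CC)(CC)CC | intermediate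
18 | C8 ketone: (3R,4S,5S)-lactone bearing the (3E)-3-(tert-butyldiphenylsilyloxymethyl)-6-(triethylsilyloxy)hex-3-enoyl group on C7 | CN(C)C[C@@H]1C(=O)O[C@H](CO[Si](C)(C)C(C)(C)C)[C@H]1C(=O)C/C(CO[Si](c2ccccc2)(c3ccccc3)C(C)(C)C)=C\CCO[Si](CC)(CC)CC | intermediate
19 | (8S)-alcohol of 18 | CN(C)C[C@@H]1C(=O)O[C@H](CO[Si](C)(C)C(C)(C)C)[C@H]1[C@@H](O)C/C(CO[Si](c2ccccc2)(c3ccccc3)C(C)(C)C)=C\CCO[Si](CC)(CC)CC | intermediate
20 | O8-TBS ether of 19 | CN(C)C[C@@H]1C(=O)O[C@H](CO[Si](C)(C)C(C)(C)C)[C@H]1[C@@H](O[Si](C)(C)C(C)(C)C)C/C(CO[Si](c2ccccc2)(c3ccccc3)C(C)(C)C)=C\CCO[Si](CC)(CC)CC | intermediate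
21 | C3 primary alcohol (TES removed from 20) | CN(C)C[C@@H]1C(=O)O[C@H](CO[Si](C)(C)C(C)(C)C)[C@H]1[C@@H](O[Si](C)(C)C(C)(C)C)C/C(CO[Si](c2ccccc2)(c3ccccc3)C(C)(C)C)=C\CCO | intermediate
22 | C3 primary iodide | CN(C)C[C@@H]1C(=O)O[C@H](CO[Si](C)(C)C(C)(C)C)[C@H]1[C@@H](O[Si](C)(C)C(C)(C)C)C/C(CO[Si](c2ccccc2)(c3ccccc3)C(C)(C)C)=C\CCI | intermediate
23 | diethylphosphonoacetic acid | CCOP(=O)(OCC)CC(=O)O | starting material
24 | ethanethiol | CCS | starting material
25 | S-ethyl 2-(diethoxyphosphoryl)ethanethioate | CCOP(=O)(OCC)CC(=O)SCC | intermediate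
26 | sodium salt of 25 (phosphonate carbanion) | [Na+].CCOP(=O)(OCC)[CH-]C(=O)SCC | intermediate (not isolated)
27 | C4 phosphonate thioester (C3 alkylated; C4 epimer mixture) | CN(C)C[C@@H]1C(=O)O[C@H](CO[Si](C)(C)C(C)(C)C)[C@H]1[C@@H](O[Si](C)(C)C(C)(C)C)C/C(CO[Si](c2ccccc2)(c3ccccc3)C(C)(C)C)=C\CCC(C(=O)SCC)P(=O)(OCC)OCC | intermediate
28 | C5 primary alcohol of 27 | CN(C)C[C@@H]1C(=O)O[C@H](CO)[C@H]1[C@@H](O[Si](C)(C)C(C)(C)C)C/C(CO[Si](c2ccccc2)(c3ccccc3)C(C)(C)C)=C\CCC(C(=O)SCC)P(=O)(OCC)OCC | intermediate
29 | C5 aldehyde | CN(C)C[C@@H]1C(=O)O[C@H](C=O)[C@H]1[C@@H](O[Si](C)(C)C(C)(C)C)C/C(CO[Si](c2ccccc2)(c3ccccc3)C(C)(C)C)=C\CCC(C(=O)SCC)P(=O)(OCC)OCC | intermediate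
30 | ten-membered S-ethyl thioester (6R,7S,8S; 11-dimethylaminomethyl; O8-TBS; C14-OTBDPS; both ring alkenes ring-cis) | CC(C)(C)[Si](C)(C)O[C@H]1C/C(CO[Si](c3ccccc3)(c4ccccc4)C(C)(C)C)=C\CC/C(C(=O)SCC)=C\[C@H]2OC(=O)[C@@H](CN(C)C)[C@H]12 | intermediate
31 | C15 enal (O8-TBS; C14-OTBDPS) | CC(C)(C)[Si](C)(C)O[C@H]1C/C(CO[Si](c3ccccc3)(c4ccccc4)C(C)(C)C)=C\CC/C(C=O)=C\[C@H]2OC(=O)[C@@H](CN(C)C)[C@H]12 | intermediate
32 | C8,C14-diol enal | O[C@H]1C/C(CO)=C\CC/C(C=O)=C\[C@H]2OC(=O)[C@@H](CN(C)C)[C@H]12 | intermediate
33 | C14 acetate with free C8 hydroxyl | O[C@H]1C/C(COC(C)=O)=C\CC/C(C=O)=C\[C@H]2OC(=O)[C@@H](CN(C)C)[C@H]12 | intermediate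
34 | ethyl 2-(hydroxymethyl)acrylate | C=C(CO)C(=O)OCC | starting material
35 | ethyl 2-[(tert-butyldimethylsilyloxy)methyl]acrylate | C=C(CO[Si](C)(C)C(C)(C)C)C(=O)OCC | intermediate
36 | 2-[(tert-butyldimethylsilyloxy)methyl]acrylic acid | C=C(CO[Si](C)(C)C(C)(C)C)C(=O)O | intermediate
37 | O8 2-[(tert-butyldimethylsilyloxy)methyl]acrylate of 33 | C=C(CO[Si](C)(C)C(C)(C)C)C(=O)O[C@H]1C/C(COC(C)=O)=C\CC/C(C=O)=C\[C@H]2OC(=O)[C@@H](CN(C)C)[C@H]12 | intermediate
38 | 11-(dimethylaminomethyl) precursor of the target | C=C(CO)C(=O)O[C@H]1C/C(COC(C)=O)=C\CC/C(C=O)=C\[C@H]2OC(=O)[C@@H](CN(C)C)[C@H]12 | intermediate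
39 | trimethylammonium iodide of 38 | C=C(CO)C(=O)O[C@H]1C/C(COC(C)=O)=C\CC/C(C=O)=C\[C@H]2OC(=O)[C@@H](C[N+](C)(C)C)[C@H]12.[I-] | intermediate (not isolated)
40 | CNP0198933.2, (6R,7R,8S) | C=C(CO)C(=O)O[C@H]1C/C(COC(C)=O)=C\CC/C(C=O)=C\[C@H]2OC(=O)C(=C)[C@H]12 | target

**Count**

Total step count: 27. Longest linear sequence: 23 steps (steps 2–14, 16–22 and 25–27).

**Steps most likely to fail**

1. Step 9. The strongly basic 2-alkyl-dithianyl anion may attack the lactone carbonyl or remove the C6 γ-proton instead of adding to C7, and slow Mannich capture would let the enolate equilibrate. The fallback replaces the cyclic dithiane by an acyclic bis(arylthio) carbanion, which is more delocalised, softer and less basic. It sets out from bromide 10: alkylation with bis(phenylthio)methyllithium (from bis(phenylthio)methane and n-BuLi, THF, 0 °C) should give the bis(phenylthio)acetal analogue of 13, F1. F1 is metalated (n-BuLi, TMEDA, THF, −20 °C), added to butenolide 2 at −78 °C and the enolate is captured with 14 to give the bis(phenylthio) ketal lactone F2. Hydrolysis of F2 with Hg(ClO4)2 and CaCO3 in aqueous THF should give ketone 18, where the route is rejoined.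

2. Step 19. Intermolecular olefination to dimers and oligomers may outrun closure of the ten-membered ring, and a slow cyclisation exposes the aldehyde to base-induced epimerisation at C6. The fallback closes the same C4=C5 bond by ring-closing metathesis and sets out from alcohol 28. Olefination of the phosphonate with aqueous formaldehyde (K2CO3, THF) should give the α-methylene thioester alcohol F3, and Dess–Martin oxidation the aldehyde F4. Methylenation with Ph3P=CH2 (THF, −78 °C) should give the C6 vinyl lactone F5. Ring-closing metathesis of F5 as its camphorsulfonate salt with the second-generation Hoveyda–Grubbs catalyst (toluene, 80 °C, 1 mM) expels ethene and should give macrocycle 30, where the route is rejoined; medium-ring metathesis favours the ring-cis alkene that is needed.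

3. Step 11. The dimethylamino group may bind the boron reagents, or the catalyst may be mismatched with the C7 centre, so that facial selectivity at C8 erodes. The fallback uses substrate-controlled reduction and inversion and sets out from ketone 18. Reduction with NaBH4 (MeOH/CH2Cl2, −78 °C) gives 19 together with its C8 epimer, the (8R)-alcohol F6, which is separated. Mitsunobu reaction of F6 with chloroacetic acid (PPh3, DIAD, toluene, 0 °C) should give the inverted (8S)-chloroacetate F7, and mild methanolysis (K2CO3, MeOH, 0 °C) releases 19, where the route is rejoined.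

**Further compounds**

F1 | step 9 | bis(phenylthio)acetal analogue of 13 (C8 bearing two phenylthio groups) | c1ccccc1SC(Sc2ccccc2)C/C(CO[Si](c3ccccc3)(c4ccccc4)C(C)(C)C)=C\CCO[Si](CC)(CC)CC
F2 | step 9 | bis(phenylthio) ketal analogue of 17 | CN(C)C[C@@H]1C(=O)O[C@H](CO[Si](C)(C)C(C)(C)C)[C@H]1C(Sc2ccccc2)(Sc3ccccc3)C/C(CO[Si](c4ccccc4)(c5ccccc5)C(C)(C)C)=C\CCO[Si](CC)(CC)CC
F3 | step 19 | α-methylene thioester alcohol (C4=CH2; C5 hydroxyl) | CN(C)C[C@@H]1C(=O)O[C@H](CO)[C@H]1[C@@H](O[Si](C)(C)C(C)(C)C)C/C(CO[Si](c2ccccc2)(c3ccccc3)C(C)(C)C)=C\CCC(=C)C(=O)SCC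
F4 | step 19 | α-methylene thioester aldehyde (C5 aldehyde) | CN(C)C[C@@H]1C(=O)O[C@H](C=O)[C@H]1[C@@H](O[Si](C)(C)C(C)(C)C)C/C(CO[Si](c2ccccc2)(c3ccccc3)C(C)(C)C)=C\CCC(=C)C(=O)SCC
F5 | step 19 | C6 vinyl lactone diene for metathesis | CN(C)C[C@@H]1C(=O)O[C@H](C=C)[C@H]1[C@@H](O[Si](C)(C)C(C)(C)C)C/C(CO[Si](c2ccccc2)(c3ccccc3)C(C)(C)C)=C\CCC(=C)C(=O)SCC
F6 | step 11 | (8R)-alcohol, C8 epimer of 19 | CN(C)C[C@@H]1C(=O)O[C@H](CO[Si](C)(C)C(C)(C)C)[C@H]1[C@H](O)C/C(CO[Si](c2ccccc2)(c3ccccc3)C(C)(C)C)=C\CCO[Si](CC)(CC)CC
F7 | step 11 | (8S)-chloroacetate of 19 | CN(C)C[C@@H]1C(=O)O[C@H](CO[Si](C)(C)C(C)(C)C)[C@H]1[C@@H](OC(=O)CCl)C/C(CO[Si](c2ccccc2)(c3ccccc3)C(C)(C)C)=C\CCO[Si](CC)(CC)CC
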